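**Assumptions (one line each)**
- Labdane numbering is used throughout (C2–Cl, C6=O, C8=C17H2, C9 side chain, C12–OH, C13 = imide CH); α is the face opposite the C10 methyl.
- N-Chloroamide 2 is treated as a purchasable reagent (otherwise one step from the parent amide with trichloroisocyanuric acid).
- The C6 configuration in 11, 14 and 15 is inconsequential because C6 ends as C=O; the expected 6α isomer is drawn.

**Retrosynthetic overview**
1. Succinimide, C12 and C13: Evans syn-aldol of keto-aldehyde 16 with a succinamoyl (R)-oxazolidinone, then N-acyl transfer closes the imide (the only ring formed, and the last).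
2. Keto-aldehyde 16 comes from 6-hydroxy Weinreb amide 14 (LiAlH4, then Dess–Martin), so the β,γ-enone is unveiled late.
3. C6 oxygen and C8 methylene: 17-nor-8-ketone → Δ6-en-8-one → Cu-catalysed β-borylation at C6 → methylenation at C8 → C–B oxidation.
4. The 8-ketone comes from 2α-chlorosclareolide by Weinreb opening, exo-selective dehydration and ozonolysis.
5. Rings A and B are bought intact as (+)-sclareolide; C2–Cl is installed first by site-selective C–H chlorination.

**Route**

Step 1
Reactants: 1 (+)-sclareolide; 2 N-tert-butyl-N-chloro-3,5-bis(trifluoromethyl)benzamide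
Product: 3, 2α-chlorosclareolide (equatorial Cl at C2, 2S)
Conditions: 2 (1.2 equiv), Cs2CO3, PhH, 55 °C, visible light
Reagents that add atoms: 2, CC(C)(C)N(Cl)C(=O)c1cc(cc(c1)C(F)(F)F)C(F)(F)F (Cl)
Why: Amidyl-radical C–H chlorination; the bulky electrophilic radical abstracts the most accessible C2–H remote from the lactone, and Cl is delivered to the α-face, away from the two syn-axial β-methyls, giving the equatorial 2α-chloride.

Step 2
Reactants: 3; 4 N,O-dimethylhydroxylamine hydrochloride
Product: 5, Weinreb amide of 2α-chloro-8α-hydroxy-13,14,15,16-tetranorlabdan-12-oic acid (tertiary 8α-OH equatorial, C17 methyl axial)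
Conditions: AlMe3, CH2Cl2, 0 °C → rt
Reagents that add atoms: 4, CNOC.Cl
Why: Aluminium-amide (Weinreb) aminolysis opens the γ-lactone without touching any stereocentre and gives a hydroxy amide that does not relactonise readily.

Step 3
Reactants: 5
Product: 6, Weinreb amide of 2α-chloro-13,14,15,16-tetranorlabd-8(17)-en-12-oic acid
Conditions: SOCl2, pyridine, CH2Cl2, −78 °C
Reagents that add atoms: none
Why: E2 dehydration via the chlorosulfite; the equatorial 8α leaving group has only the axial C17 methyl hydrogens anti-periplanar, so the exocyclic alkene forms selectively.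

Step 4
Reactants: 6; 7 ozone
Product: 8, Weinreb amide of 2α-chloro-8-oxo-13,14,15,16,17-pentanorlabdan-12-oic acid
Conditions: O3, CH2Cl2/MeOH, −78 °C; then Me2S
Reagents that add atoms: 7, [O-][O+]=O
Why: Ozonolysis of the only alkene; the amide and chloride are inert, and C9 keeps its thermodynamically preferred equatorial side chain.

Step 5
Reactants: 8
Product: 9, the Δ6-en-8-one (C6=C7 conjugated to the C8 ketone)
Conditions: LDA, THF, −78 °C; then N-tert-butylbenzenesulfinimidoyl chloride, −78 °C
Reagents that add atoms: none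
Why: Mukaiyama dehydrogenation; kinetic deprotonation occurs at the C7 methylene (not the C9 methine or the much less acidic amide α-CH2), and syn-elimination of the α-sulfilimine gives the enone.

Step 6
Reactants: 9; 10 bis(pinacolato)diboron
Product: 11, 6α-(pinacolboryl)-8-ketone
Conditions: CuCl (5 mol %), DPEphos (5 mol %), NaOt-Bu (10 mol %), MeOH (2 equiv), THF, rt
Reagents that add atoms: 10, CC1(C)OB(OC1(C)C)B1OC(C)(C)C(C)(C)O1
Why: Cu(I)–boryl conjugate borylation puts boron on the β-carbon (C6), from the α-face because the β-face is blocked by the axial C19/C20 methyls; the boronate serves as a masked, non-eliminable hydroxyl.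

Step 7
Reactants: 11; 12 dibromomethane; 13 sodium perborate tetrahydrate
Product: 14, Weinreb amide of 2α-chloro-6α-hydroxy-13,14,15,16-tetranorlabd-8(17)-en-12-oic acid
Conditions: Zn, CH2Br2, TiCl4 (Lombardo reagent), THF/CH2Cl2, 0 °C → rt; then crude boronate, NaBO3·4H2O, THF/H2O, rt
Reagents that add atoms: 12, BrCBr (CH2); 13, [Na+].[Na+].O[B-]1(O)OO[B-](O)(O)OO1 (O)
Why: Takai–Lombardo methylenation is non-basic (no C9 epimerisation or β-elimination) and ketone-selective over the amide, and perborate then oxidises C–B to C–OH with retention.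

Step 8
Reactants: 14
Product: 15, 2α-chloro-6α-hydroxy-13,14,15,16-tetranorlabd-8(17)-en-12-al
Conditions: LiAlH4 (2 equiv), THF, −78 → 0 °C; aq. Rochelle salt
Reagents that add atoms: none
Why: Weinreb reduction stops at the chelated tetrahedral intermediate and releases the aldehyde on work-up; the hindered equatorial chloride and the alkene are untouched.

Step 9
Reactants: 15
Product: 16, 2α-chloro-6-oxo-13,14,15,16-tetranorlabd-8(17)-en-12-al
Conditions: Dess–Martin periodinane, NaHCO3, CH2Cl2, 0 °C → rt; used directly
Reagents that add atoms: none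
Why: Buffered Dess–Martin oxidation converts the homoallylic alcohol into the β,γ-unsaturated ketone under neutral conditions without conjugating the alkene, and leaves the aldehyde alone.

Step 10
Reactants: 17 (R)-4-benzyl-2-oxazolidinone; 18 succinic anhydride
Product: 19, 4-[(4R)-4-benzyl-2-oxooxazolidin-3-yl]-4-oxobutanoic acid
Conditions: n-BuLi, THF, −78 °C; then 18, −78 → 0 °C
Reagents that add atoms: 18, O=C1CCC(=O)O1
Why: N-Acylation of the lithiated oxazolidinone by ring-opening of the cyclic anhydride.

Step 11
Reactants: 19; 20 ammonia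
Product: 21, 4-[(4R)-4-benzyl-2-oxooxazolidin-3-yl]-4-oxobutanamide
Conditions: i-BuOCOCl, N-methylmorpholine, THF, −20 °C; then NH3 (0.5 M in dioxane, 1.05 equiv), −20 → 0 °C
Reagents that add atoms: 20, N
Why: Mixed-anhydride amidation; the anhydride is far more electrophilic than the acyl oxazolidinone, and stoichiometric ammonia at low temperature avoids premature imide closure.

Step 12
Reactants: 16; 21 (1.5 equiv)
Product: 22, (4R)-4-benzyl-3-[(2R,3S)-2-(2-amino-2-oxoethyl)-3-hydroxy-4-(decalinyl)butanoyl]oxazolidin-2-one (12S,13R)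
Conditions: 21, Bu2BOTf (2.0 equiv per 21), Et3N (2.2 equiv per 21), CH2Cl2, −78 → 0 °C; then 16, −78 → −20 °C; pH 7 buffer, MeOH, H2O2, 0 °C
Reagents that add atoms: 21, NC(=O)CCC(=O)N1[C@H](Cc2ccccc2)COC1=O
Why: Evans syn-aldol; the Z-boron enolate reacts through a Zimmerman–Traxler chair in which the (R)-benzyl auxiliary sets 13R and 12S together, and the aldehyde reacts far faster than the hindered C6 ketone.

Step 13
Reactants: 22
Product: 23, haterumaimide G (auxiliary 17 is released)
Conditions: Et3N (1 equiv), CH2Cl2, 0 °C → rt; pH 5 buffer quench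
Reagents that add atoms: none
Why: Intramolecular N-acyl transfer (5-exo-trig) of the primary amide onto the activated acyl oxazolidinone forms the succinimide; C13 is not epimerised under this mild base.

**Compound list**

1 | (+)-sclareolide | C[C@@]12CC[C@H]3C(C)(C)CCC[C@]3(C)[C@H]1CC(=O)O2 | starting material
2 | N-tert-butyl-N-chloro-3,5-bis(trifluoromethyl)benzamide | CC(C)(C)N(Cl)C(=O)c1cc(cc(c1)C(F)(F)F)C(F)(F)F | starting material (reagent)
3 | 2α-chlorosclareolide | C[C@@]12CC[C@H]3C(C)(C)C[C@H](Cl)C[C@]3(C)[C@H]1CC(=O)O2 | intermediate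
4 | N,O-dimethylhydroxylamine hydrochloride | CNOC.Cl | starting material
5 | 2α-chloro-8α-hydroxy-tetranorlabdan-12-oic acid Weinreb amide | C[C@@]1(O)CC[C@H]2C(C)(C)C[C@H](Cl)C[C@]2(C)[C@H]1CC(=O)N(C)OC | intermediate
6 | 2α-chloro-tetranorlabd-8(17)-en-12-oic acid Weinreb amide | C=C1CC[C@H]2C(C)(C)C[C@H](Cl)C[C@]2(C)[C@H]1CC(=O)N(C)OC | intermediate
7 | ozone | [O-][O+]=O | starting material (reagent)
8 | 2α-chloro-8-oxo-17-nor Weinreb amide | O=C1CC[C@H]2C(C)(C)C[C@H](Cl)C[C@]2(C)[C@H]1CC(=O)N(C)OC | intermediate
9 | 2α-chloro-8-oxo-17-nor-6-ene Weinreb amide | O=C1C=C[C@H]2C(C)(C)C[C@H](Cl)C[C@]2(C)[C@H]1CC(=O)N(C)OC | intermediate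
10 | bis(pinacolato)diboron | CC1(C)OB(OC1(C)C)B1OC(C)(C)C(C)(C)O1 | starting material
11 | 6α-Bpin-2α-chloro-8-oxo-17-nor Weinreb amide | O=C1C[C@H](B3OC(C)(C)C(C)(C)O3)[C@H]2C(C)(C)C[C@H](Cl)C[C@]2(C)[C@H]1CC(=O)N(C)OC | intermediate
12 | dibromomethane | BrCBr | starting material (reagent)
13 | sodium perborate (tetrahydrate) | [Na+].[Na+].O[B-]1(O)OO[B-](O)(O)OO1 | starting material (reagent)
14 | 2α-chloro-6α-hydroxy-tetranorlabd-8(17)-en-12-oic acid Weinreb amide | C=C1C[C@H](O)[C@H]2C(C)(C)C[C@H](Cl)C[C@]2(C)[C@H]1CC(=O)N(C)OC | intermediate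
15 | 2α-chloro-6α-hydroxy-tetranorlabd-8(17)-en-12-al | C=C1C[C@H](O)[C@H]2C(C)(C)C[C@H](Cl)C[C@]2(C)[C@H]1CC=O | intermediate
16 | 2α-chloro-6-oxo-tetranorlabd-8(17)-en-12-al | C=C1CC(=O)[C@H]2C(C)(C)C[C@H](Cl)C[C@]2(C)[C@H]1CC=O | intermediate
17 | (R)-4-benzyl-2-oxazolidinone | O=C1N[C@H](Cc2ccccc2)CO1 | starting material
18 | succinic anhydride | O=C1CCC(=O)O1 | starting material
19 | 4-[(4R)-4-benzyl-2-oxooxazolidin-3-yl]-4-oxobutanoic acid | OC(=O)CCC(=O)N1[C@H](Cc2ccccc2)COC1=O | intermediate
20 | ammonia | N | starting material (reagent)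
21 | 4-[(4R)-4-benzyl-2-oxooxazolidin-3-yl]-4-oxobutanamide | NC(=O)CCC(=O)N1[C@H](Cc2ccccc2)COC1=O | intermediate
22 | Evans syn-aldol adduct (12S,13R) | C=C1CC(=O)[C@H]2C(C)(C)C[C@H](Cl)C[C@]2(C)[C@H]1C[C@H](O)[C@@H](CC(N)=O)C(=O)N1[C@H](Cc2ccccc2)COC1=O | intermediate
23 | haterumaimide G | C=C1CC(=O)[C@H]2C(C)(C)C[C@H](Cl)C[C@]2(C)[C@H]1C[C@H](O)[C@H]1CC(=O)NC1=O | target

**Totals**
- Total steps: 13 (11 on the main line plus 2 for aldol partner 21).
- Longest linear sequence: 11 steps from sclareolide (steps 1–9, 12, 13).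

**Three steps most likely to fail, with fallbacks**

1. Step 12 (aldol on the keto-aldehyde). Excess Bu2BOTf/Et3N, needed because the carboxamide ties up boron, could enolise the C6 ketone and give the conjugated Δ7-enone or an intramolecular aldol.
   Fallback: protect 14 as its 6-O-TES ether, reduce to the aldehyde, and run the aldol and imide closure with no ketone present. Then TBS-protect C12–OH, remove TES selectively, oxidise C6 with Dess–Martin and desilylate with HF·pyridine (about four extra steps).

2. Step 7 (methylenation of the hindered C8 ketone next to a Bpin and a Weinreb amide). The ketone may react sluggishly, or the low-valent Ti may attack the N–O bond.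
   Fallback: drop the 17-nor detour and keep C17 throughout. Dehydrate 5 to the Δ7-ene, oxidise C6 with CrO3·3,5-dimethylpyrazole to the 7-en-6-one, epoxidise with H2O2/NaOH, and open with SmI2 to the 8α-hydroxy-6-ketone. Reduce and acetylate C6, then repeat the exo-selective SOCl2/pyridine dehydration.

3. Step 13 (imide closure). The amine base could isomerise the β,γ-enone before cyclisation is complete.
   Fallback: use the 3-cyanopropanoyl (R)-oxazolidinone as aldol donor under standard 1:1 Evans stoichiometry, then unmask nitrogen under neutral conditions by Pt-catalysed nitrile hydration (Ghaffar–Parkins catalyst, aq. EtOH). The resulting amide cyclises thermally onto the acyl oxazolidinone with no base present.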